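**Retrosynthetic overview**
- No ring is formed: both benzene rings are bought intact, and the only task is the nine-carbon ketone chain.
- Key disconnection: C2–C3 of the nonanone chain. C2 is used as an α-keto cation (enolonium, a2) equivalent, the α-bromo ketone; C3 is the primary carbon of a B-alkyl-9-BBN. The bond forms by a 1,2-shift in a boron ate complex.
- The borane comes from in-flask hydroboration of a 7-arylhept-1-ene, made by copper-catalysed coupling of a silyl-protected 4-bromophenol Grignard reagent with 7-bromohept-1-ene.
- The α-bromo ketone comes from 2',6'-dimethoxyacetophenone through its silyl enol ether; the phenol silyl ether is cleaved in the same flask as the key step.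

Assumption: the SMILES has no stereocentre and no stereogenic double bond, so the target is achiral and there is no configuration to set; the one compound drawn is made. Compounds are numbered in the order they appear in the forward route.

**Step 1**
Reactants: 1 (4-bromophenoxy)(tert-butyl)dimethylsilane; 2 7-bromohept-1-ene
Product: 4 tert-butyl[4-(hept-6-en-1-yl)phenoxy]dimethylsilane, via arylmagnesium bromide 3 (not isolated)
Conditions: 1, Mg, THF, reflux; then 2, Li2CuCl4 (3 mol %), THF, 0 °C → rt
Reagents that add atoms: none
Why: Copper-catalysed Grignard cross-coupling (Kochi type): the aryl Grignard reagent displaces the primary bromide of 2, while the aryl silyl ether and the remote terminal alkene are inert; no stereocentre is involved.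

**Step 2**
Reactants: 5 1-(2,6-dimethoxyphenyl)ethan-1-one
Product: 7 2-bromo-1-(2,6-dimethoxyphenyl)ethan-1-one, via silyl enol ether 6 (not isolated)
Conditions: Me3SiOTf, Et3N, CH2Cl2, 0 °C; then NBS (1.0 equiv), 0 °C → rt
Reagents that add atoms: N-bromosuccinimide (NBS), O=C1CCC(=O)N1Br
Why: Soft enolisation followed by electrophilic bromination of the silyl enol ether, which is far more nucleophilic than the dimethoxyarene, so bromine goes only to the α-carbon and gives the a2 partner; no stereocentre is involved.

**Step 3**
Reactants: 4 tert-butyl[4-(hept-6-en-1-yl)phenoxy]dimethylsilane; 7 2-bromo-1-(2,6-dimethoxyphenyl)ethan-1-one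
Product: 10 1-(2,6-dimethoxyphenyl)-9-(4-hydroxyphenyl)nonan-1-one, via B-alkyl-9-BBN 8 (not isolated), via silyl-protected ketone 9 (not isolated)
Conditions: 4 (1.15 equiv), 9-BBN (1.10 equiv), THF, 0 °C → rt; then 7 (1.0 equiv), KOC6H3-2,6-tBu2 (1.05 equiv, stock solution in THF, slow addition), 0 °C → rt; then AcOH, Bu4NF (3 equiv each), THF, rt
Reagents that add atoms: none
Why: Anti-Markovnikov hydroboration gives the primary alkylborane; the hindered phenoxide forms the α-bromo enolate of 7, which adds to boron, and the ate complex undergoes 1,2-migration of the primary alkyl group (in preference to the bicyclic ring bonds) onto the α-carbon with loss of bromide (Brown α-alkylation of α-halo ketones with organoboranes); protonolysis of the boron enolate and buffered fluoride desilylation then release the achiral target. The alkene is kept in slight excess over 9-BBN so that no B–H remains to reduce the ketone.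

**Compound list**
1 | (4-bromophenoxy)(tert-butyl)dimethylsilane | CC(C)(C)[Si](C)(C)Oc1ccc(Br)cc1 | starting material
2 | 7-bromohept-1-ene | C=CCCCCCBr | starting material
3 | {4-[(tert-butyldimethylsilyl)oxy]phenyl}magnesium bromide | CC(C)(C)[Si](C)(C)Oc1ccc([Mg]Br)cc1 | intermediate
4 | tert-butyl[4-(hept-6-en-1-yl)phenoxy]dimethylsilane | C=CCCCCCc1ccc(O[Si](C)(C)C(C)(C)C)cc1 | intermediate
5 | 1-(2,6-dimethoxyphenyl)ethan-1-one (2',6'-dimethoxyacetophenone) | COc1cccc(OC)c1C(C)=O | starting material
6 | {[1-(2,6-dimethoxyphenyl)ethenyl]oxy}trimethylsilane | COc1cccc(OC)c1C(=C)O[Si](C)(C)C | intermediate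
7 | 2-bromo-1-(2,6-dimethoxyphenyl)ethan-1-one | COc1cccc(OC)c1C(=O)CBr | intermediate
8 | 9-(7-{4-[(tert-butyldimethylsilyl)oxy]phenyl}heptyl)-9-borabicyclo[3.3.1]nonane | CC(C)(C)[Si](C)(C)Oc1ccc(CCCCCCCB2C3CCCC2CCC3)cc1 | intermediate
9 | 9-{4-[(tert-butyldimethylsilyl)oxy]phenyl}-1-(2,6-dimethoxyphenyl)nonan-1-one | COc1cccc(OC)c1C(=O)CCCCCCCCc1ccc(O[Si](C)(C)C(C)(C)C)cc1 | intermediate
10 | 1-(2,6-dimethoxyphenyl)-9-(4-hydroxyphenyl)nonan-1-one | COc1cccc(OC)c1C(=O)CCCCCCCCc1ccc(O)cc1 | target

**Totals**
Total step count: 3 (step 3 telescopes hydroboration, C–C coupling and desilylation in one flask).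
Longest linear sequence: 2 steps (1 → 4 → 10, or 5 → 7 → 10).

**Steps most likely to fail and fallbacks** (ranked by risk: step 3 > step 2 > step 1; listed in route order)

Step 1. Risk: sluggish copper-catalysed substitution or biaryl homocoupling. Fallback: reverse the roles of the partners and use a palladium-catalysed Kumada–Corriu coupling. It sets out from 2: Mg in THF converts 2 into hept-6-en-1-ylmagnesium bromide F1, which is coupled with 1 using PdCl2(dppf) (2 mol %) in THF at reflux. It comes back to the route at 4.

Step 2. Risk: NBS attacking the electron-rich ring at C3, or dibromination. Fallback: introduce bromine as a nucleophile, not an electrophile. It sets out from 5: trifluoroacetylation (LiN(SiMe3)2, CF3CO2CH2CF3, THF, −78 °C) gives 1-(2,6-dimethoxyphenyl)-4,4,4-trifluorobutane-1,3-dione F2. Detrifluoroacetylative diazo transfer (MsN3, Et3N, MeCN/H2O, rt) then gives 2-diazo-1-(2,6-dimethoxyphenyl)ethan-1-one F3. Aqueous HBr (48 %) in Et2O at 0 °C protonates the diazo carbon and bromide displaces N2. It comes back to the route at 7.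

Step 3. Risk: the phenoxide degrades 7, or a ring B–C bond of the bicycle migrates instead of the chain. Fallback: base-free diazo ketone–trialkylborane alkylation (Hooz reaction), which keeps the same C2–C3 bond and the same a2 logic. It sets out from 5 and 4. Compound 5 is converted, as in the fallback to step 2, via 1-(2,6-dimethoxyphenyl)-4,4,4-trifluorobutane-1,3-dione F2 into 2-diazo-1-(2,6-dimethoxyphenyl)ethan-1-one F3. Compound 4 (3.1 equiv) with BH3·THF (THF, 0 °C → rt) gives tris(7-{4-[(tert-butyldimethylsilyl)oxy]phenyl}heptyl)borane F4. F3 is added to F4 in THF containing 2 equiv H2O at 0 °C → rt; one chain migrates from boron to the diazo carbon with loss of N2, and hydrolysis of the enol borinate gives the ketone. It comes back to the route at 9, which is desilylated with Bu4NF/AcOH as in step 3 to give 10. This fallback uses only one of the three chains on boron.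

**Further compounds**
F1 | step 1 | hept-6-en-1-ylmagnesium bromide | C=CCCCCC[Mg]Br
F2 | step 2 | 1-(2,6-dimethoxyphenyl)-4,4,4-trifluorobutane-1,3-dione | COc1cccc(OC)c1C(=O)CC(=O)C(F)(F)F
F3 | step 2 | 2-diazo-1-(2,6-dimethoxyphenyl)ethan-1-one | COc1cccc(OC)c1C(=O)C=[N+]=[N-]
F4 | step 3 | tris(7-{4-[(tert-butyldimethylsilyl)oxy]phenyl}heptyl)borane | B(CCCCCCCc1ccc(O[Si](C)(C)C(C)(C)C)cc1)(CCCCCCCc1ccc(O[Si](C)(C)C(C)(C)C)cc1)CCCCCCCc1ccc(O[Si](C)(C)C(C)(C)C)cc1
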